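**Assumptions.** Artopetelin C has no stereocentres and the aryl–benzofuran axis rotates freely, so the target is achiral and no stereocontrol is needed. tert‑Butyl (2‑methylbut‑3‑en‑2‑yl) carbonate (5) is treated as a catalogue reagent; if it is not, it is one step from 2‑methylbut‑3‑en‑2‑ol and Boc2O. The route is a design from known reaction types and has not been run.

## Retrosynthetic overview

1. Last steps: global desilylation, preceded by an aromatic Claisen of a 6‑O‑prenyl ether to set the C7 1,1‑dimethylallyl group (the para position is the C3a ring fusion, so no para‑Claisen is possible).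
2. The C2–aryl bond comes from a Negishi coupling of a 2‑benzofuranylzinc with a chroman‑5‑yl triflate.
3. The triflate comes from phloroglucinol: the chroman ring is formed first, the C6 prenyl is delivered by Claisen from a 5‑O‑(1,1‑dimethylallyl) ether (only one free ortho site), and that same oxygen then becomes the triflate.
4. The benzofuran comes from commercial 4,6‑dihydroxybenzofuran‑3(2H)‑one (6‑O‑prenylation, 4‑O‑silylation, reduction/dehydration).
5. Ring order: chroman (step 1), then aromatisation of the purchased furanone to the benzofuran (step 8), then fragment union (step 9).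

## Route

**Step 1**
Reactants: 1 phloroglucinol; 2 isoprene
Product: 3 2,2‑dimethylchroman‑5,7‑diol
Conditions: 85% H3PO4, xylene, 30–35 °C (1 in 3‑fold excess)
Reagents that add atoms: isoprene (2), C=CC(C)=C
Why: Acid‑catalysed Friedel–Crafts prenylation followed by Markovnikov ring closure of the ortho OH gives the chroman; all positions of 1 are equivalent, and excess 1 suppresses bis‑annulation.

**Step 2**
Reactants: 3
Product: 4 2,2‑dimethyl‑7‑(triisopropylsilyloxy)chroman‑5‑ol
Conditions: TIPSCl (1.0 equiv), imidazole, DMF, 0 °C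
Reagents that add atoms: TIPSCl, CC(C)[Si](Cl)(C(C)C)C(C)C
Why: Sterically controlled monosilylation; the 7‑OH has two ortho hydrogens, whereas the 5‑OH is flanked by the C4 methylene.

**Step 3**
Reactants: 4; 5 tert‑butyl (2‑methylbut‑3‑en‑2‑yl) carbonate
Product: 6 5‑(2‑methylbut‑3‑en‑2‑yloxy)‑2,2‑dimethyl‑7‑(triisopropylsilyloxy)chroman
Conditions: Pd(PPh3)4 (5 mol %), THF, 0 °C
Reagents that add atoms: carbonate 5, C=CC(C)(C)OC(=O)OC(C)(C)C (delivers the C5H9 unit; CO2 and t‑BuOH are lost)
Why: Decarboxylative Tsuji–Trost O‑allylation; at low temperature the phenoxide attacks the more substituted terminus of the π‑prenyl‑Pd complex, giving the tertiary (1,1‑dimethylallyl) ether.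

**Step 4**
Reactants: 6
Product: 7 2,2‑dimethyl‑6‑(3‑methylbut‑2‑en‑1‑yl)‑7‑(triisopropylsilyloxy)chroman‑5‑ol
Conditions: toluene, 110–120 °C, sealed tube
Reagents that add atoms: none
Why: Aromatic Claisen rearrangement; C6 is the only unsubstituted ortho position (C4a is blocked), and allyl inversion converts the 1,1‑dimethylallyl ether into a normal prenyl group.

**Step 5**
Reactants: 7
Product: 8 2,2‑dimethyl‑6‑(3‑methylbut‑2‑en‑1‑yl)‑7‑(triisopropylsilyloxy)chroman‑5‑yl trifluoromethanesulfonate
Conditions: Tf2O, pyridine, CH2Cl2, –20 to 0 °C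
Reagents that add atoms: Tf2O, O=S(=O)(OS(=O)(=O)C(F)(F)F)C(F)(F)F
Why: O‑sulfonylation of the hindered phenol turns the oxygen that directed the Claisen into the cross‑coupling leaving group; the alkene and aryl silyl ether are inert.

**Step 6**
Reactants: 9 4,6‑dihydroxybenzofuran‑3(2H)‑one; 10 prenyl bromide
Product: 11 4‑hydroxy‑6‑(3‑methylbut‑2‑en‑1‑yloxy)benzofuran‑3(2H)‑one
Conditions: K2CO3 (1.05 equiv), DMF, 0 °C to rt
Reagents that add atoms: prenyl bromide (10), CC(C)=CCBr
Why: Williamson etherification at the 6‑OH, which is para to the ketone, more acidic and unhindered; the 4‑OH is hydrogen‑bonded to C3=O and reacts more slowly.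

**Step 7**
Reactants: 11
Product: 12 6‑(3‑methylbut‑2‑en‑1‑yloxy)‑4‑(triisopropylsilyloxy)benzofuran‑3(2H)‑one
Conditions: TIPSCl, imidazole, DMAP (cat.), DMF, rt
Reagents that add atoms: TIPSCl, CC(C)[Si](Cl)(C(C)C)C(C)C
Why: Silylation of the remaining phenol; TIPS is chosen because it tolerates hydride, n‑BuLi and 190 °C, resists O→O migration, and later shields C5.

**Step 8**
Reactants: 12
Product: 13 6‑(3‑methylbut‑2‑en‑1‑yloxy)‑4‑(triisopropylsilyloxy)benzofuran
Conditions: NaBH4, MeOH–THF, 0 °C; then 1 M HCl, rt (telescoped)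
Reagents that add atoms: none
Why: Ketone reduction gives a benzylic alcohol flanked by ortho/para oxygens, which undergoes E1 dehydration on mild acid to the aromatic benzofuran; the prenyl and TIPS ethers survive brief dilute acid.

**Step 9**
Reactants: 13 (1.3 equiv); 8
Product: 14 2‑[2,2‑dimethyl‑6‑(3‑methylbut‑2‑en‑1‑yl)‑7‑(triisopropylsilyloxy)chroman‑5‑yl]‑6‑(3‑methylbut‑2‑en‑1‑yloxy)‑4‑(triisopropylsilyloxy)benzofuran
Conditions: n‑BuLi, THF, –78 °C; ZnCl2, –78 °C to rt; then 8, XPhos Pd G3 (3 mol %), THF, 60 °C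
Reagents that add atoms: none beyond the two reactants
Why: Benzofuran C2–H is the most acidic site and is lithiated selectively; Negishi coupling with a bulky biarylphosphine tolerates the di‑ortho‑substituted, electron‑rich triflate because the nucleophile has no ortho substituents.

**Step 10**
Reactants: 14
Product: 15 7‑(2‑methylbut‑3‑en‑2‑yl)‑2‑[2,2‑dimethyl‑6‑(3‑methylbut‑2‑en‑1‑yl)‑7‑(triisopropylsilyloxy)chroman‑5‑yl]‑4‑(triisopropylsilyloxy)benzofuran‑6‑ol
Conditions: PhNEt2, BSA (2 equiv), 190 °C, sealed tube; aqueous work‑up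
Reagents that add atoms: none (the transient TMS ether is lost on work‑up)
Why: Aromatic Claisen of the prenyl ether with allyl inversion gives the 1,1‑dimethylallyl group. C7 is favoured over C5 because the C6–C7 bond has the higher π‑bond order in benzofuran (as in 7‑allyloxycoumarin giving the 8‑allyl product) and C5 is shielded by the adjacent OTIPS. In‑situ silylation suppresses abnormal‑Claisen and cyclisation side reactions.

**Step 11**
Reactants: 15
Product: 16 Artopetelin C
Conditions: TBAF (2.5 equiv), AcOH (2.5 equiv), THF, 0 °C to rt, under Ar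
Reagents that add atoms: none
Why: Fluoride cleavage of both aryl TIPS ethers under buffered, non‑acidic conditions leaves the ortho‑prenyl and ortho‑(1,1‑dimethylallyl) phenols uncyclised.

## Compound list

1 | phloroglucinol | Oc1cc(O)cc(O)c1 | starting material
2 | isoprene | C=CC(C)=C | starting material
3 | 2,2‑dimethylchroman‑5,7‑diol | CC1(C)CCc2c(O)cc(O)cc2O1 | intermediate
4 | 2,2‑dimethyl‑7‑(triisopropylsilyloxy)chroman‑5‑ol | CC1(C)CCc2c(O)cc(O[Si](C(C)C)(C(C)C)C(C)C)cc2O1 | intermediate
5 | tert‑butyl (2‑methylbut‑3‑en‑2‑yl) carbonate | C=CC(C)(C)OC(=O)OC(C)(C)C | starting material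
6 | 5‑(2‑methylbut‑3‑en‑2‑yloxy)‑2,2‑dimethyl‑7‑(triisopropylsilyloxy)chroman | C=CC(C)(C)Oc1cc(O[Si](C(C)C)(C(C)C)C(C)C)cc2OC(C)(C)CCc12 | intermediate
7 | 2,2‑dimethyl‑6‑prenyl‑7‑(triisopropylsilyloxy)chroman‑5‑ol | CC(C)=CCc1c(O)c2CCC(C)(C)Oc2cc1O[Si](C(C)C)(C(C)C)C(C)C | intermediate
8 | 2,2‑dimethyl‑6‑prenyl‑7‑(triisopropylsilyloxy)chroman‑5‑yl triflate | CC(C)=CCc1c(OS(=O)(=O)C(F)(F)F)c2CCC(C)(C)Oc2cc1O[Si](C(C)C)(C(C)C)C(C)C | intermediate
9 | 4,6‑dihydroxybenzofuran‑3(2H)‑one | O=C1COc2cc(O)cc(O)c12 | starting material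
10 | prenyl bromide (1‑bromo‑3‑methylbut‑2‑ene) | CC(C)=CCBr | starting material
11 | 4‑hydroxy‑6‑(prenyloxy)benzofuran‑3(2H)‑one | CC(C)=CCOc1cc(O)c2C(=O)COc2c1 | intermediate
12 | 6‑(prenyloxy)‑4‑(triisopropylsilyloxy)benzofuran‑3(2H)‑one | CC(C)=CCOc1cc(O[Si](C(C)C)(C(C)C)C(C)C)c2C(=O)COc2c1 | intermediate
13 | 6‑(prenyloxy)‑4‑(triisopropylsilyloxy)benzofuran | CC(C)=CCOc1cc(O[Si](C(C)C)(C(C)C)C(C)C)c2ccoc2c1 | intermediate
14 | 2‑[2,2‑dimethyl‑6‑prenyl‑7‑(TIPSO)chroman‑5‑yl]‑6‑(prenyloxy)‑4‑(TIPSO)benzofuran | CC(C)=CCOc1cc(O[Si](C(C)C)(C(C)C)C(C)C)c2cc(-c3c(CC=C(C)C)c(O[Si](C(C)C)(C(C)C)C(C)C)cc4OC(C)(C)CCc34)oc2c1 | intermediate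
15 | 7‑(1,1‑dimethylallyl)‑2‑[2,2‑dimethyl‑6‑prenyl‑7‑(TIPSO)chroman‑5‑yl]‑4‑(TIPSO)benzofuran‑6‑ol | C=CC(C)(C)c1c(O)cc(O[Si](C(C)C)(C(C)C)C(C)C)c2cc(-c3c(CC=C(C)C)c(O[Si](C(C)C)(C(C)C)C(C)C)cc4OC(C)(C)CCc34)oc12 | intermediate
16 | Artopetelin C (achiral) | C=CC(C)(C)c1c(O)cc(O)c2cc(-c3c(CC=C(C)C)c(O)cc4c3CCC(C)(C)O4)oc12 | target

## Summary

**Total steps:** 11 (steps 1–5 for the chroman triflate, steps 6–8 for the benzofuran, steps 9–11 for union, Claisen and deprotection).

**Longest linear sequence:** 8 steps (1 → 3 → 4 → 6 → 7 → 8 → 14 → 15 → 16).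

**Three steps most likely to fail, with fallbacks**

1. **Step 10, late Claisen.** Risks are C5 versus C7 regiochemistry, abnormal Claisen or dihydrofuran formation, and thermal deprenylation. Fallback: install the reverse‑prenyl group before the benzofuran exists, on a symmetric arene. 2,6‑Dihydroxy‑4‑prenyloxybenzaldehyde (from 2,4,6‑trihydroxybenzaldehyde) has its para site blocked by CHO and two equivalent ortho sites, so only 3‑(1,1‑dimethylallyl)‑2,4,6‑trihydroxybenzaldehyde can form. Bis‑silylation leaves the hindered, chelated OH free; the salicylaldehyde is then converted to the 2‑bromobenzofuran (Ramirez dibromo‑olefination, Cu‑catalysed C–O cyclisation) and joined by Suzuki coupling to the boronate made from 8.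

2. **Step 2, site‑selective monosilylation of diol 3.** Fallback: make the ring as 5,7‑dihydroxy‑2,2‑dimethylchroman‑4‑one (phloroglucinol, 3,3‑dimethylacrylic acid, MsOH/P2O5). The 5‑OH is locked by a strong hydrogen bond to C4=O, so silylation occurs only at O7. The C4 carbonyl is then removed via the o‑quinone methide (ClCO2Et/Et3N, then NaBH4 in aqueous THF) to reach 4 without relying on sterics.

3. **Step 9, Negishi coupling at the di‑ortho‑substituted, electron‑rich triflate.** Fallback: form the furan ring last instead of coupling to a preformed benzofuran. A B‑ring carrying carbon at C5 is made from 3,5‑dihydroxybenzaldehyde (bis‑O‑tert‑prenylation, double Claisen, mono‑cyclisation to the chroman, silylation, Ohira–Bestmann to the aryl alkyne). This is joined to an A‑ring o‑iodophenol by Sonogashira coupling and 5‑endo‑dig cyclisation, which is much less sensitive to ortho substituents on the alkyne partner.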